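**Retrosynthetic overview**
- The plan rests on C3 and C4 of ring C: both are oxygen-bearing, carbonyl-derived carbons held apart by the chain C4a–C8a–O1–C2, so the C3–C4 bond can be made by reductive coupling of an aryl aldehyde (C4) with a tethered alpha-aryloxy aldehyde (C3).
- 19 ⇐ 18 (MOM cleavage) ⇐ 17 (oxidation at C4) ⇐ cis-3,4-diol 15 (acetylation at O3 only) ⇐ dialdehyde 13 (C3–C4, SmI2 pinacol closure of ring C).
- 13 ⇐ O1–C2 ether bond by Mitsunobu inversion of methyl (S)-mandelate with salicylaldehyde 9, then reduction and re-oxidation; C2 is the only stereocentre brought in.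
- 9 ⇐ phloroglucinol: mono-silylation, bis-MOM protection, lithiation between the MOM ethers and prenylation (C6), desilylation, ortho-formylation (the future C4).
- Ring order: ring A (phloroglucinol) and ring B (phenyl of the mandelate) are bought in; ring C is the only ring formed, in step 9.

Key step: step 9

Step 1
Reactants: 1 phloroglucinol (benzene-1,3,5-triol)
Product: 2 5-{[tri(propan-2-yl)silyl]oxy}benzene-1,3-diol
Conditions: TIPSCl (1.0 equiv), imidazole, DMF, 0 °C to rt; 1 in threefold excess
Reagents that add atoms: chlorotri(propan-2-yl)silane (TIPSCl), CC(C)[Si](Cl)(C(C)C)C(C)C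
Why: Silyl ether formation on a threefold-symmetric triol is statistical, but with the triol in excess and a bulky silyl chloride the mono-ether should dominate, and unreacted 1 is washed out with water.

Step 2
Reactants: 2 5-{[tri(propan-2-yl)silyl]oxy}benzene-1,3-diol
Product: 3 [3,5-bis(methoxymethoxy)phenoxy]tri(propan-2-yl)silane
Conditions: MOMCl (3 equiv), i-Pr2NEt, CH2Cl2, 0 °C to rt
Reagents that add atoms: chloromethyl methyl ether (MOMCl), COCCl
Why: O-Alkylation of both remaining phenols with the alpha-chloro ether under a hindered amine base (MOM ether formation), conditions under which the aryl silyl ether neither migrates nor cleaves.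

Step 3
Reactants: 3 [3,5-bis(methoxymethoxy)phenoxy]tri(propan-2-yl)silane; 4 prenyl bromide (1-bromo-3-methylbut-2-ene)
Product: 6 [3,5-bis(methoxymethoxy)-4-(3-methylbut-2-enyl)phenoxy]tri(propan-2-yl)silane, via aryllithium 5 (not isolated)
Conditions: n-BuLi (1.2 equiv), THF, 0 °C, 1 h; then CuI (10 mol%), 4, −78 °C to rt
Reagents that add atoms: none
Why: Directed ortho-metalation: the C–H between the two MOM ethers is coordinated from both sides and is lithiated in preference to the positions next to the bulky silyl ether, and the aryllithium is then alkylated by prenyl bromide under copper catalysis at the primary carbon (SN2) without allylic transposition.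

Step 4
Reactants: 6 [3,5-bis(methoxymethoxy)-4-(3-methylbut-2-enyl)phenoxy]tri(propan-2-yl)silane
Product: 7 3,5-bis(methoxymethoxy)-4-(3-methylbut-2-enyl)phenol
Conditions: TBAF (1.1 equiv), AcOH (1.1 equiv), THF, 0 °C to rt
Reagents that add atoms: none
Why: Fluoride cleaves the aryl O–Si bond (desilylation driven by the Si–F bond), and buffering with acetic acid keeps the medium near neutral while the MOM acetals and the prenyl group are inert.

Step 5
Reactants: 7 3,5-bis(methoxymethoxy)-4-(3-methylbut-2-enyl)phenol
Product: 9 6-hydroxy-2,4-bis(methoxymethoxy)-3-(3-methylbut-2-enyl)benzaldehyde, via hydroxymethylphenol 8 (not isolated)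
Conditions: MgCl2 (2 equiv), Et3N (4 equiv), paraformaldehyde (6 equiv), MeCN, reflux
Reagents that add atoms: paraformaldehyde (as formaldehyde), C=O
Why: Magnesium-mediated ortho-formylation of a phenol (Casnati–Skattebøl reaction): the magnesium phenoxide directs formaldehyde to an ortho carbon, both ortho positions are equivalent and the para position is blocked, and the hydroxymethyl intermediate 8 is oxidised to the aldehyde by hydride transfer to a second formaldehyde.

Step 6
Reactants: 9 6-hydroxy-2,4-bis(methoxymethoxy)-3-(3-methylbut-2-enyl)benzaldehyde; 10 methyl (S)-mandelate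
Product: 11 methyl (2R)-2-[2-formyl-3,5-bis(methoxymethoxy)-4-(3-methylbut-2-enyl)phenoxy]-2-phenylacetate
Conditions: PPh3 (1.5 equiv), DIAD (1.5 equiv), THF, 0 °C to rt
Reagents that add atoms: none
Why: Mitsunobu etherification: the acidic salicylaldehyde hydroxyl attacks the oxyphosphonium-activated carbinol carbon of 10 in an SN2 displacement with inversion, which converts the (S)-alcohol into the (R)-aryl ether that becomes C2 of the target, the alpha-ester group disfavouring ionisation and loss of configuration.

Step 7
Reactants: 11 methyl (2R)-2-[2-formyl-3,5-bis(methoxymethoxy)-4-(3-methylbut-2-enyl)phenoxy]-2-phenylacetate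
Product: 12 (2R)-2-[2-(hydroxymethyl)-3,5-bis(methoxymethoxy)-4-(3-methylbut-2-enyl)phenoxy]-2-phenylethanol
Conditions: LiBH4 (3 equiv), THF, 0 °C to rt; aq. NH4Cl
Reagents that add atoms: none
Why: Hydride reduction of the aryl aldehyde and of the alpha-aryloxy ester to the two primary alcohols with LiBH4, a weakly basic hydride donor that should not deprotonate the stereocentre next to the ester.

Step 8
Reactants: 12 (2R)-2-[2-(hydroxymethyl)-3,5-bis(methoxymethoxy)-4-(3-methylbut-2-enyl)phenoxy]-2-phenylethanol
Product: 13 (2R)-2-[2-formyl-3,5-bis(methoxymethoxy)-4-(3-methylbut-2-enyl)phenoxy]-2-phenylacetaldehyde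
Conditions: Dess–Martin periodinane (3 equiv, one portion), CH2Cl2, 0 °C to rt; cold aq. Na2S2O3/NaHCO3 wash; crude product used at once
Reagents that add atoms: none
Why: Dess–Martin oxidation of both primary alcohols to aldehydes in a medium free of amine base, which is the usual way to make aldehydes with an enolisable alpha stereocentre; the dialdehyde is not chromatographed but taken on immediately.

Step 9
Reactants: 13 (2R)-2-[2-formyl-3,5-bis(methoxymethoxy)-4-(3-methylbut-2-enyl)phenoxy]-2-phenylacetaldehyde
Product: 15 (2R,3S,4S)-5,7-bis(methoxymethoxy)-6-(3-methylbut-2-enyl)-2-phenylchromane-3,4-diol, via samarium diolate 14 (not isolated)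
Conditions: SmI2 (2.5 equiv, 0.1 M in THF), t-BuOH (2 equiv), THF, −78 °C, slow addition of 13 at high dilution; pH 7 phosphate buffer; chromatography on Et3N-deactivated silica
Reagents that add atoms: none
Why: SmI2 transfers one electron to the conjugated aryl aldehyde; the benzylic ketyl, bound to trivalent samarium, adds to the tethered aliphatic aldehyde carbon in a 6-exo-trig closure of ring C, and a second equivalent of SmI2 reduces the resulting oxygen radical to the bridged diolate 14, which gives 15 on buffered work-up. The closest known reaction type is the SmI2-mediated intramolecular pinacol coupling of 1,6-dialdehydes, alpha-alkoxy dialdehydes included, to cyclic cis-1,2-diols. C3 and C4 are the new stereocentres, and their cis relation should follow from both oxygens being held on one samarium centre while the bond forms. The configuration of C3 relative to C2 should be set by a half-chair transition state with the C2 phenyl pseudo-equatorial and the aldehyde oxygen turned away from the C2–O1 dipole, which places O3 trans to phenyl and leads to the (2R,3S,4S) isomer; C2 itself is carried over unchanged because the medium is neither basic nor strongly acidic. The step needs the first electron to go to the aryl aldehyde and not to the alpha-aryloxy aldehyde, whose ketyl could expel the aryloxide: conjugation with ring A should make the aryl aldehyde the more easily reduced carbonyl in HMPA-free THF at −78 °C, and ring closure of its ketyl should be faster than a second reduction. High dilution and slow addition should suppress intermolecular coupling.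

Step 10
Reactants: 15 (2R,3S,4S)-5,7-bis(methoxymethoxy)-6-(3-methylbut-2-enyl)-2-phenylchromane-3,4-diol
Product: 17 (2R,3S,4S)-4-hydroxy-5,7-bis(methoxymethoxy)-6-(3-methylbut-2-enyl)-2-phenylchroman-3-yl acetate, via stannylene acetal 16 (not isolated)
Conditions: Bu2SnO (1.1 equiv), toluene, 4 Å MS, 100 °C; then AcCl (1.05 equiv), 0 °C; pH 7 buffer
Reagents that add atoms: acetyl chloride, CC(=O)Cl
Why: Regioselective acylation through a dibutylstannylene acetal: for a cis-diol on a six-membered ring the tin acetal activates the equatorial oxygen, here O3, while the pseudo-axial benzylic O4 is also shielded by the peri substituent at C5, so that the acetate is placed on C3 with its configuration unchanged.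

Step 11
Reactants: 17 (2R,3S,4S)-4-hydroxy-5,7-bis(methoxymethoxy)-6-(3-methylbut-2-enyl)-2-phenylchroman-3-yl acetate
Product: 18 (2R,3R)-5,7-bis(methoxymethoxy)-6-(3-methylbut-2-enyl)-4-oxo-2-phenylchroman-3-yl acetate
Conditions: Dess–Martin periodinane (1.5 equiv), CH2Cl2, 0 °C to rt
Reagents that add atoms: none
Why: Dess–Martin oxidation of the remaining benzylic C4 carbinol to the aryl ketone under non-basic conditions, so that the neighbouring acetate does not migrate and C2 and C3 are not enolised; the C4 stereocentre is removed and C3 changes only its descriptor.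

Step 12
Reactants: 18 (2R,3R)-5,7-bis(methoxymethoxy)-6-(3-methylbut-2-enyl)-4-oxo-2-phenylchroman-3-yl acetate
Product: 19 (2R,3R)-5,7-dihydroxy-6-(3-methylbut-2-enyl)-4-oxo-2-phenylchroman-3-yl acetate
Conditions: ZnBr2 (2 equiv), n-PrSH (4 equiv), CH2Cl2, 0 °C, short reaction time; pH 7 buffer
Reagents that add atoms: none
Why: Lewis acid-assisted thiolysis of both aryl MOM acetals: ZnBr2 activates the acetal and the thiol takes up the methoxymethyl cation in an aprotic medium, which should spare the secondary acetate, the prenyl double bond and the epimerisable C2 and C3 centres.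

**Compound list**
1 | phloroglucinol (benzene-1,3,5-triol) | Oc1cc(O)cc(O)c1 | starting material
2 | 5-{[tri(propan-2-yl)silyl]oxy}benzene-1,3-diol | CC(C)[Si](Oc1cc(O)cc(O)c1)(C(C)C)C(C)C | intermediate
3 | [3,5-bis(methoxymethoxy)phenoxy]tri(propan-2-yl)silane | COCOc1cc(OCOC)cc(O[Si](C(C)C)(C(C)C)C(C)C)c1 | intermediate
4 | prenyl bromide (1-bromo-3-methylbut-2-ene) | CC(C)=CCBr | starting material
5 | {2,6-bis(methoxymethoxy)-4-[tri(propan-2-yl)silyloxy]phenyl}lithium | [Li]c1c(OCOC)cc(O[Si](C(C)C)(C(C)C)C(C)C)cc1OCOC | intermediate
6 | [3,5-bis(methoxymethoxy)-4-(3-methylbut-2-enyl)phenoxy]tri(propan-2-yl)silane | COCOc1cc(O[Si](C(C)C)(C(C)C)C(C)C)cc(OCOC)c1CC=C(C)C | intermediate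
7 | 3,5-bis(methoxymethoxy)-4-(3-methylbut-2-enyl)phenol | COCOc1cc(O)cc(OCOC)c1CC=C(C)C | intermediate
8 | 2-(hydroxymethyl)-3,5-bis(methoxymethoxy)-4-(3-methylbut-2-enyl)phenol (present as its magnesium salt) | OCc1c(O)cc(OCOC)c(CC=C(C)C)c1OCOC | intermediate
9 | 6-hydroxy-2,4-bis(methoxymethoxy)-3-(3-methylbut-2-enyl)benzaldehyde | O=Cc1c(O)cc(OCOC)c(CC=C(C)C)c1OCOC | intermediate
10 | methyl (S)-mandelate | COC(=O)[C@@H](O)c1ccccc1 | starting material
11 | methyl (2R)-2-[2-formyl-3,5-bis(methoxymethoxy)-4-(3-methylbut-2-enyl)phenoxy]-2-phenylacetate | COC(=O)[C@H](Oc1cc(OCOC)c(CC=C(C)C)c(OCOC)c1C=O)c1ccccc1 | intermediate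
12 | (2R)-2-[2-(hydroxymethyl)-3,5-bis(methoxymethoxy)-4-(3-methylbut-2-enyl)phenoxy]-2-phenylethanol | OC[C@H](Oc1cc(OCOC)c(CC=C(C)C)c(OCOC)c1CO)c1ccccc1 | intermediate
13 | (2R)-2-[2-formyl-3,5-bis(methoxymethoxy)-4-(3-methylbut-2-enyl)phenoxy]-2-phenylacetaldehyde | O=C[C@H](Oc1cc(OCOC)c(CC=C(C)C)c(OCOC)c1C=O)c1ccccc1 | intermediate
14 | O3,O4-bis(diiodosamarium) diolate of 15 (trivalent samarium, cis) | I[Sm](I)O[C@H]1[C@@H](O[Sm](I)I)c2c(cc(OCOC)c(CC=C(C)C)c2OCOC)O[C@@H]1c1ccccc1 | intermediate
15 | (2R,3S,4S)-5,7-bis(methoxymethoxy)-6-(3-methylbut-2-enyl)-2-phenylchromane-3,4-diol (2,3-trans, 3,4-cis) | O[C@H]1[C@@H](O)c2c(cc(OCOC)c(CC=C(C)C)c2OCOC)O[C@@H]1c1ccccc1 | intermediate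
16 | O3,O4-dibutylstannylene acetal of 15 (2,2-dibutyl-1,3,2-dioxastannolane fused to C3–C4) | CCCC[Sn]1(CCCC)O[C@H]2[C@@H](O1)c1c(cc(OCOC)c(CC=C(C)C)c1OCOC)O[C@@H]2c1ccccc1 | intermediate
17 | (2R,3S,4S)-4-hydroxy-5,7-bis(methoxymethoxy)-6-(3-methylbut-2-enyl)-2-phenylchroman-3-yl acetate | CC(=O)O[C@H]1[C@@H](O)c2c(cc(OCOC)c(CC=C(C)C)c2OCOC)O[C@@H]1c1ccccc1 | intermediate
18 | (2R,3R)-5,7-bis(methoxymethoxy)-6-(3-methylbut-2-enyl)-4-oxo-2-phenylchroman-3-yl acetate | CC(=O)O[C@H]1C(=O)c2c(cc(OCOC)c(CC=C(C)C)c2OCOC)O[C@@H]1c1ccccc1 | intermediate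
19 | (2R,3R)-5,7-dihydroxy-6-(3-methylbut-2-enyl)-4-oxo-2-phenylchroman-3-yl acetate | CC(=O)O[C@H]1C(=O)c2c(cc(O)c(CC=C(C)C)c2O)O[C@@H]1c1ccccc1 | target

**Step count**
Total: 12 steps. Longest linear sequence: 12 steps (1 to 19); 4 and 10 are bought in.

**Steps most likely to fail**

Step 9. What may go wrong:
- electron transfer to the alpha-aryloxy aldehyde followed by expulsion of the aryloxide (C2–O1 cleavage);
- plain reduction of either aldehyde without C–C bond formation;
- ring closure on the face that puts O3 cis to the phenyl group.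

Fallback: setting out again from 13 and returning to the route at 15, the coupling is moved from a free ketyl radical anion to a metal-templated closure. 13 would be added to [V2Cl3(THF)6]2[Zn2Cl6] (divalent vanadium, made from VCl3(THF)3 and zinc dust) in CH2Cl2 at room temperature, so that both carbonyl oxygens are bound to the metal before electrons are transferred. This reagent class is known for pinacol couplings of alpha-heteroatom-substituted aldehydes to syn-1,2-diols without beta-elimination or loss of the alpha stereocentre. Work-up with aqueous tartrate should give 15. This fallback makes no new compound (F0).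

Step 8. What may go wrong:
- enolisation of the alpha-aryloxy-alpha-phenyl aldehyde during oxidation, work-up or storage, which erodes the configuration at C2;
- closure of a mono-aldehyde to a seven-membered lactol that is oxidised further to a lactone.

Fallback: setting out from 9 and returning at 13, the C3 aldehyde is reached by reduction of a thioester instead of re-oxidation of an alcohol, so that 12 and the oxidant are avoided. (S)-Mandelic acid would be converted with ethanethiol and DCC into S-ethyl (2S)-2-hydroxy-2-phenylethanethioate F1. Mitsunobu etherification of 9 with F1 (PPh3, DIAD, THF, inversion) should give S-ethyl (2R)-2-[2-formyl-3,5-bis(methoxymethoxy)-4-(3-methylbut-2-enyl)phenoxy]-2-phenylethanethioate F2. Fukuyama reduction of F2 (Et3SiH, Pd/C, acetone, rt) should then deliver 13 under neutral conditions with the aryl aldehyde untouched, and the filtered solution can go straight into step 9.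

Step 10. What may go wrong:
- acylation at O4 as well as at O3;
- migration of the acetyl group from O3 to the cis O4 during work-up.

Fallback: setting out from 15 and returning at 18, the order of events is reversed. The electron-rich benzylic C4 carbinol would be oxidised chemoselectively with DDQ (dioxane, rt; benzylic hydride abstraction, the aliphatic C3 carbinol being inert) to (2R,3R)-3-hydroxy-5,7-bis(methoxymethoxy)-6-(3-methylbut-2-enyl)-2-phenyl-2,3-dihydro-4H-chromen-4-one F3. Its only free hydroxyl would then be acetylated (Ac2O, pyridine, cat. DMAP, 0 °C) to give 18.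

**Further compounds**
F0 | step 9 | none | none
F1 | step 8 | S-ethyl (2S)-2-hydroxy-2-phenylethanethioate | CCSC(=O)[C@@H](O)c1ccccc1
F2 | step 8 | S-ethyl (2R)-2-[2-formyl-3,5-bis(methoxymethoxy)-4-(3-methylbut-2-enyl)phenoxy]-2-phenylethanethioate | CCSC(=O)[C@H](Oc1cc(OCOC)c(CC=C(C)C)c(OCOC)c1C=O)c1ccccc1
F3 | step 10 | (2R,3R)-3-hydroxy-5,7-bis(methoxymethoxy)-6-(3-methylbut-2-enyl)-2-phenyl-2,3-dihydro-4H-chromen-4-one | O[C@H]1C(=O)c2c(cc(OCOC)c(CC=C(C)C)c2OCOC)O[C@@H]1c1ccccc1
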